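The runs were computed on assumed constants, noise included.

| setting | alder | oak | cedar | birch |
|---|---|---|---|---|
| Sbt | 100 mM | 60.0 mM | 300 mM | 100 mM |
| Ptn | 300 mM | 260 mM | 300 mM | 300 mM |
| Ctl | 8.00 mM | 8.00 mM | 8.00 mM | 8.00 mM |
| Pdt |  |  |  | 30.0 mM |
| time |  |  |  | 29 min |

| run | time / min | [Pdt] / mM |
|---|---|---|
| alder run | 1.2 | 3.5 |
| alder run | 2.6 | 7.5 |
| alder run | 5.8 | 15.3 |
| alder run | 13 | 29.3 |
| alder run | 29 | 46.6 |
| oak run | 1.2 | 2.0 |
| oak run | 2.6 | 4.9 |
| oak run | 5.8 | 8.4 |
| oak run | 13 | 16.0 |
| oak run | 29 | 26.7 |
| cedar run | 1.2 | 11.1 |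
| cedar run | 2.6 | 21.7 |
| cedar run | 5.8 | 43.4 |
| cedar run | 13 | 75.6 |
| cedar run | 29 | 110.7 |

(each reading ± 0.3 mM)

- Overall: Sbt + Ptn -> Pdt, with Ctl as catalyst.
- Constant volume, constant temperature.
- "The second partner" is Ptn.
- An order is taken over about fifteen percent of the charge, up and down.
- A share of Pdt counts the Pdt that was charged too.

* the exponent of [Ptn] in the starting rate at the charge of the alder run (at the point where two percent of the Sbt have become Pdt)
* the exponent of [Sbt] in the starting rate at the charge of the alder run (at the point where two percent of the Sbt have become Pdt) (one fixed amount of Pdt, the same in the runs compared)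
* Pdt in the birch run at 29 min, as a share of the Sbt charged

**The leftover.** At 29 min the alder run has 53.4 mM of its 100 mM of Sbt not showing as Pdt, and I start from that remainder. I call the pace of a stretch the logarithm of the ratio of the leftovers at its two ends, divided by its length. With Ptn in excess in the alder run, this is a pseudo-first-order constant. Between 13 min and 29 min the alder run has a late pace of 0.0175 min⁻¹. That is slower than the 0.0300 min⁻¹ of its first 2.6 min.

**The ceiling.** The birch run is the alder charge plus 30.0 mM of Pdt. If that Pdt neither speeds nor slows the run and itself stays whole, the birch run adds the alder run's 46.6 mM and stands at 76.6 %.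

**The floor.** The cedar run has a late pace of 0.0106 min⁻¹, with Pdt between 75.6 mM and 110.7 mM. Held over the whole birch run, it gives a loose floor of 56.5 %. To tighten it, I note that the alder run's late stretch begins at 29.3 mM of Pdt, close to the birch charge. So I let the birch run keep the alder late pace for 29 min, which gives 69.9 %. This floor too counts the 30.0 mM charged as kept whole, and the birch run climbs past that stretch's 46.6 mM, so it is my judgement and not a proof.

**The orders.** Tripling Sbt from the alder to the cedar run gives an exponent of 0.967 from the readings at 2.6 min. The paces to 13 min in the oak and alder runs give my reading for Ptn, 0.779, from a contrast of 13.3 % in Ptn.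

**The forecast.** It gives 0.7 for Ptn, 1 for Sbt and 72 % for the birch run, inside my tightened bracket , and it calls its Ptn order “poorly fixed because only this small, noisy contrast bears on it”.

**The result.** The flask gives 1.0 for Ptn, 1.0 for Sbt and 70.3 % for the birch run.

    2 Ctl ⇌ Ctl2, settled at all times (112.0 M⁻¹)
    Ctl2 + Sbt + Ptn → Pdt + Ctl2 (54.00 M⁻² min⁻¹)
    Pdt → G (0.007740 min⁻¹)
    2 Sbt → L (0.02814 M⁻¹ min⁻¹)

**Late pace again.** The birch result of 70.3 % lies just above my tightened floor. By the step from Pdt to G, the 30.0 mM charged keeps 24.0 mM at 29 min, so the rest of the birch result is 46.3 mM, beside the alder run's reading of 46.6 mM. On that remainder the birch run shows a pace of 0.0215 min⁻¹, faster than the late pace of 0.0175 min⁻¹. Carried to the oak run, the late pace puts a quarter of the Sbt charged as Pdt at 16.4 min, and the oak run reaches that mark earlier, at 11.9 min.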